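**Plan**

- Numbering: ring A is C1 (OMe), C2 (H), C3–C5 (Br), C6 (O-aryl); ring B is C1' (ether O), C3' and C5' (Br), C6' (OH).
- Retrosynthesis: the C4–Br bond is cut first (back to a C4 amine), then the C3, C5, C3' and C5' C–Br bonds, then O–CH3 and a benzyl group on the ring B oxygen. The remaining 2-aryloxy-4-nitrophenol is cut through C5–C6 and C2–C3 into an aryloxyacetone and nitromalonaldehyde, and the aryloxyacetone at its O–CH2 bond.
- Forward: ring B is bought as 2-(benzyloxy)phenol and alkylated with chloroacetone. Ring A is then built on that oxygen by [3+3] condensation, followed by methylation, hydrogenation, fourfold bromination and Sandmeyer bromination.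
- Enabling feature: ring A has bromine at C4 and at both neighbours C3 and C5, beside oxygens at C1 and C6. A C4 nitrogen can direct the C3/C5 bromines and then be exchanged for bromine, and the annulation puts nitro exactly at C4 with C6 already carrying the ring B oxygen.
- Stereochemistry: none; the target is achiral and no stereocentre arises on the way.

Key step: step 2

Assumption: sodium nitromalonaldehyde is taken as the commercial monohydrate; it is shock-sensitive and would be handled in solution behind a shield.

**Route**

Step 1
Reactants: 1 2-(benzyloxy)phenol; 2 chloroacetone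
Product: 3 1-[2-(benzyloxy)phenoxy]propan-2-one
Conditions: K2CO3, KI (cat.), acetone, reflux
Reagents that add atoms: none
Why: Williamson ether synthesis in which the potassium phenoxide of 1 displaces chloride from the carbonyl-activated primary carbon of 2 by SN2 (iodide catalysis through the more reactive iodoacetone), while the benzyl ether is inert to the mild base.

Step 2
Reactants: 3 1-[2-(benzyloxy)phenoxy]propan-2-one; 4 sodium nitromalonaldehyde (monohydrate)
Product: 6 2-[2-(benzyloxy)phenoxy]-4-nitrophenol, via open-chain nitronate 5 (not isolated)
Conditions: NaOH (2 equiv), H2O/EtOH, rt, several days; then 2 M HCl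
Reagents that add atoms: none
Why: Base-mediated [3+3] benzannulation by double aldol condensation: the more acidic aryloxy-bearing methylene of 3 adds as its enolate to one formyl group of the nitromalonaldehyde anion and loses water to give open-chain nitronate 5 (new C5–C6 bond), whose methyl-derived enolate then adds to the second formyl group (new C2–C3 bond), and a second dehydration with tautomerization gives the 4-nitrophenolate that acid liberates as 6. The closest known reaction type is the condensation of sodium nitromalonaldehyde with ketones enolizable on both sides to give 4-nitrophenols (acetone to 4-nitrophenol, substituted methyl ketones to 2-substituted 4-nitrophenols), applied here to an aryloxyacetone. Ring A is closed by a 6-(enolendo)-exo-trig intramolecular aldol addition, and aromatization makes the sequence irreversible. No stereocentre is formed. The step needs cross-condensation to outrun self-aldolization of 3, which the far higher electrophilicity of the formyl groups and the inability of the delocalized nitromalonaldehyde anion to self-condense should secure, and it needs a single regiochemistry, which connectivity guarantees because the carbonyl carbon lies between the aryloxy carbon and the methyl carbon and can only become C1, with the ring B oxygen on C6 and nitro on C4, whichever α-carbon reacts first.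

Step 3
Reactants: 6 2-[2-(benzyloxy)phenoxy]-4-nitrophenol
Product: 7 1-(benzyloxy)-2-(2-methoxy-5-nitrophenoxy)benzene
Conditions: MeI, K2CO3, DMF, rt
Reagents that add atoms: iodomethane, CI
Why: Williamson O-methylation in which the acidic 4-nitrophenol is fully deprotonated by K2CO3 and its phenoxide is methylated by SN2, fixing the C1 methoxy group while the ring B oxygen stays masked as the benzyl ether.

Step 4
Reactants: 7 1-(benzyloxy)-2-(2-methoxy-5-nitrophenoxy)benzene
Product: 8 2-(5-amino-2-methoxyphenoxy)phenol
Conditions: H2 (1 atm), 10% Pd/C, AcOH (2 equiv), MeOH/EtOAc, rt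
Reagents that add atoms: none
Why: Heterogeneous catalytic hydrogenation reduces the nitro group to the amine and cleaves the benzyl ether by hydrogenolysis in one operation; it is placed before any C–Br bond exists so that hydrodehalogenation cannot occur, acetic acid keeps the aniline from retarding the O-debenzylation, and the methyl and diaryl ethers are stable.

Step 5
Reactants: 8 2-(5-amino-2-methoxyphenoxy)phenol
Product: 9 2-(3-amino-2,4-dibromo-6-methoxyphenoxy)-4,6-dibromophenol
Conditions: Br2 (4.0 equiv), NaOAc, AcOH, 10 °C to rt
Reagents that add atoms: bromine, BrBr
Why: Electrophilic aromatic bromination under substituent control: the C4 amino group (para position blocked by C1–OMe) directs bromine to its ortho carbons C3 and C5, the C6' hydroxyl directs bromine to its ortho carbon C5' and para carbon C3', these four sites are far more activated than the remaining C–H positions, and the acetate buffer with exact stoichiometry should limit oxidation and a fifth bromination.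

Step 6
Reactants: 9 2-(3-amino-2,4-dibromo-6-methoxyphenoxy)-4,6-dibromophenol
Product: 11 2,4-dibromo-6-(2,3,4-tribromo-6-methoxyphenoxy)phenol, via diazonium bromide 10 (not isolated)
Conditions: NaNO2, 48% aq HBr, AcOH, 0–5 °C; then CuBr, 48% aq HBr, 60 °C
Reagents that add atoms: hydrogen bromide, Br (supplies the C4 bromine through CuBr, Br[Cu]); sodium nitrite, [Na+].[O-]N=O (supplies one nitrogen of intermediate 10 only, lost again as N2)
Why: Sandmeyer reaction in which diazotization gives diazonium salt 10 and CuBr reduces it by single-electron transfer to an aryl radical that takes bromine from copper bromide with loss of N2; the hydrobromic acid medium makes any halide exchange ortho to the diazonium group degenerate, and azo coupling is excluded because the ortho and para positions of the ring B phenol are already substituted.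

**Compound list**

1 | 2-(benzyloxy)phenol | Oc1ccccc1OCc1ccccc1 | starting material
2 | chloroacetone (1-chloropropan-2-one) | CC(=O)CCl | starting material
3 | 1-[2-(benzyloxy)phenoxy]propan-2-one | CC(=O)COc1ccccc1OCc1ccccc1 | intermediate
4 | sodium nitromalonaldehyde (used as the monohydrate) | [Na+].[O-]C=C(C=O)[N+](=O)[O-] | starting material
5 | sodium salt (nitronate form) of (3E)-4-[2-(benzyloxy)phenoxy]-2-nitro-5-oxohex-3-enal, formed in the flask and not isolated | CC(=O)/C(Oc1ccccc1OCc1ccccc1)=C\C(C=O)=[N+]([O-])[O-].[Na+] | intermediate
6 | 2-[2-(benzyloxy)phenoxy]-4-nitrophenol | Oc1ccc([N+](=O)[O-])cc1Oc1ccccc1OCc1ccccc1 | intermediate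
7 | 1-(benzyloxy)-2-(2-methoxy-5-nitrophenoxy)benzene | COc1ccc([N+](=O)[O-])cc1Oc1ccccc1OCc1ccccc1 | intermediate
8 | 2-(5-amino-2-methoxyphenoxy)phenol | COc1ccc(N)cc1Oc1ccccc1O | intermediate
9 | 2-(3-amino-2,4-dibromo-6-methoxyphenoxy)-4,6-dibromophenol | COc1cc(Br)c(N)c(Br)c1Oc1cc(Br)cc(Br)c1O | intermediate
10 | 2,6-dibromo-3-(3,5-dibromo-2-hydroxyphenoxy)-4-methoxybenzenediazonium bromide, formed in the flask and not isolated | COc1cc(Br)c([N+]#N)c(Br)c1Oc1cc(Br)cc(Br)c1O.[Br-] | intermediate
11 | 2,4-dibromo-6-(2,3,4-tribromo-6-methoxyphenoxy)phenol | COc1cc(Br)c(Br)c(Br)c1Oc1cc(Br)cc(Br)c1O | target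

**Summary**

Total step count: 6. Longest linear sequence: 6 steps (1 → 3 → 6 → 7 → 8 → 9 → 11).

Steps most likely to fail:

Step 2 (annulation). Self-aldolization of ketone 3 or decay of 4 in alkali may outrun the cross-condensation, and the lipophilic ketone may mix poorly with the aqueous salt. Fallback: the diaryl ether would be made by C–O coupling instead of ring construction. 2-(Benzyloxy)phenol 1 would be coupled with commercial 2-bromo-4-nitroanisole in an Ullmann diaryl ether synthesis for hindered partners (CuI, picolinic acid, K3PO4, DMSO, 90 °C), which should give methyl ether 7 directly. The fallback sets out from 1 and returns to the route at 7; it makes no compound outside the list.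

Step 5 (fourfold bromination). Oxidative degradation of the electron-rich 4-alkoxyaniline ring (ipso attack para to nitrogen) may compete with substitution, and control over the number and position of bromines across two activated rings may be lost. Fallback: the rings would be brominated in separate stages, each when the other ring is unreactive. Setting out from 7, the benzyl ether would be cleaved without touching the nitro or methoxy group (BCl3, pentamethylbenzene, CH2Cl2, −78 °C) to give 2-(2-methoxy-5-nitrophenoxy)phenol F1. Br2 (2 equiv) in AcOH should then brominate only the phenol ring, ring A being deactivated by the nitro group, to give 2,4-dibromo-6-(2-methoxy-5-nitrophenoxy)phenol F2. Hydrogenation over sulfided Pt/C, which spares aryl bromides, would give 2-(5-amino-2-methoxyphenoxy)-4,6-dibromophenol F3. N-Bromosuccinimide (2 equiv, MeCN, 0 °C) should then brominate the two carbons ortho to the amine, the activated positions of ring B being occupied, which returns the route to 9.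

Step 6 (Sandmeyer). Diazotization of the hindered, weakly basic amine may be incomplete, the diazonium ion may be diverted to hydro-dediazoniation or hydrolysis, and the free ring B phenol may be nitrosated or oxidized. Fallback: the Sandmeyer reaction would be run before the ring B phenol is set free. Setting out from 7, hydrogenation over sulfided Pt/C in EtOAc (nitro reduced, benzyl ether kept) would give 3-[2-(benzyloxy)phenoxy]-4-methoxyaniline F4. N-Bromosuccinimide (2 equiv, MeCN, 0 °C) would give 3-[2-(benzyloxy)phenoxy]-2,6-dibromo-4-methoxyaniline F5. Diazotization (NaNO2, 48% aq HBr, AcOH, 0–5 °C) to 3-[2-(benzyloxy)phenoxy]-2,6-dibromo-4-methoxybenzenediazonium bromide F6 (not isolated) and treatment with CuBr would give 1-(benzyloxy)-2-(2,3,4-tribromo-6-methoxyphenoxy)benzene F7. BCl3 with pentamethylbenzene (CH2Cl2, −78 °C) would cleave the benzyl ether to 2-(2,3,4-tribromo-6-methoxyphenoxy)phenol F8. Br2 (2 equiv) in AcOH would then brominate the phenol ring ortho and para to the hydroxyl, ring A being deactivated by three bromines, which comes back to the route at target 11.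

**Further compounds**

F0 | step 2 | none | none
F1 | step 5 | 2-(2-methoxy-5-nitrophenoxy)phenol | COc1ccc([N+](=O)[O-])cc1Oc1ccccc1O
F2 | step 5 | 2,4-dibromo-6-(2-methoxy-5-nitrophenoxy)phenol | COc1ccc([N+](=O)[O-])cc1Oc1cc(Br)cc(Br)c1O
F3 | step 5 | 2-(5-amino-2-methoxyphenoxy)-4,6-dibromophenol | COc1ccc(N)cc1Oc1cc(Br)cc(Br)c1O
F4 | step 6 | 3-[2-(benzyloxy)phenoxy]-4-methoxyaniline | COc1ccc(N)cc1Oc1ccccc1OCc1ccccc1
F5 | step 6 | 3-[2-(benzyloxy)phenoxy]-2,6-dibromo-4-methoxyaniline | COc1cc(Br)c(N)c(Br)c1Oc1ccccc1OCc1ccccc1
F6 | step 6 | 3-[2-(benzyloxy)phenoxy]-2,6-dibromo-4-methoxybenzenediazonium bromide | COc1cc(Br)c([N+]#N)c(Br)c1Oc1ccccc1OCc1ccccc1.[Br-]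
F7 | step 6 | 1-(benzyloxy)-2-(2,3,4-tribromo-6-methoxyphenoxy)benzene | COc1cc(Br)c(Br)c(Br)c1Oc1ccccc1OCc1ccccc1
F8 | step 6 | 2-(2,3,4-tribromo-6-methoxyphenoxy)phenol | COc1cc(Br)c(Br)c(Br)c1Oc1ccccc1O
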